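The question is how the rate of making Z at 5.0% conversion of L answers to the charge of D, so the moment of that conversion comes first.

1. factor on the rate of making Z when 5.0% of the L are converted if D is charged twice over
2. factor on the rate when 5.0% of the L are converted if D is charged at 0.030 mM instead

| setting | noon | dawn | flask |
|---|---|---|---|
| L | 0.065 M | 0.065 M | 0.065 M |
| X | 1.3 mM | 1.3 mM | 1.30 mM |
| D | 0.46 mM | 0.73 mM | 0.33 mM |
| remark | run made earlier | run made earlier |  |

| run | time / h | Z / % | L / % |
|---|---|---|---|
| noon | 2.50 | 1.0 | 96.5 |
| noon | 8.00 | 8.8 | 89.7 |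
| noon | 15.0 | 25.9 | 70.8 |
| noon | 20.0 | 45.4 | 52.7 |
| noon | 30.0 | 88.3 | 8.4 |
| dawn | 2.50 | 0.7 | 96.6 |
| dawn | 5.00 | 6.0 | 92.8 |
| dawn | 8.00 | 13.5 | 84.0 |
| dawn | 15.0 | 41.9 | 55.3 |
| dawn | 30.0 | 98.1 | 0 |

(readings scatter by 0.5 percentage points)

- on the list of suspects stand: G <-> E; L + J -> G; L + X -> Q; D -> J; E -> J + Z

At 8.00 h the noon readings of L and Z leave 1.5 percentage points of L unaccounted for. X is charged at 2.00% of L, which is close to that gap, so L + X -> Q is taken to run early, and the asked conversion means Z at 3.00%.

But Z starts slowly. At 8.00 h the dawn Z stands 1.53 times the noon Z, against 1.59 in D. From 8.00 h to 15.0 h the noon Z grows 2.94-fold, while the square of time grows 3.52-fold. So Z is read as roughly proportional to [D] times the square of time, the sign of a slow D -> J (an induction period).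

Scaling the noon reading gives the arrival time, the time at which a flask reaches the asked conversion: 5.51 h for the flask at 0.33 mM. At fixed Z the rate goes as one over the arrival time, hence as the square root of [D]. This reckoning gives 1.41 for the doubled charge. At 0.030 mM the arrival time is 18.3 h, and the factor is 0.301. That arrival lies later than 15.0 h, where the noon growth already fell short of the square, so this factor is held to be high.

The forecast gives 1.44 and 0.25, the latter lower than this reckoning: "At fixed conversion, the order in D is about one half, not one."

The flask gives 1.44 and 0.252.

    G ⇌ E (K = 0.660, k = 52.2 /h)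
    L + J → G (k = 47200 /M/h)
    L + X → Q (k = 90.2 /M/h)
    D → J (k = 0.0432 /h)
    E → J + Z (k = 29.6 /h)

The flask at 0.33 mM reaches the asked conversion at 5.46 h, against the arrival time of 5.51 h. With D turning to J at 0.043 /h, the share of D turned by that arrival time is 21.2%. For a charge of 0.030 mM the arrival time of 18.3 h is the square-law estimate, not a time read from that flask, and the share reckoned for it is 54.6%. The charge ratio times these two reckoned shares gives 0.234, against 0.252.

Readings and results are calculated for an exercise, noise included.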